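## Retrosynthetic overview

1. Target 12 ⇐ hexa-O-methyl ether 11 by global O-demethylation.
2. Both pyranone rings of 11 ⇐ bis(hydroxymethylene ketone) 7 by one double aryl C–H oxygenation and ring closure (the O1–C8a bonds). Each aroyl ring has a single ortho C–H, so the 6,8''-pattern is fixed by the biaryl substitution.
3. 7 ⇐ bis-deoxybenzoin 6 (Claisen formylation) ⇐ biaryl 3 + two equivalents of acid 4 (double Friedel–Crafts acylation).
4. 3 ⇐ bromide 1 + boronic acid 2 (Suzuki coupling). Ring order: biaryl first, then both pyranone rings together in step 4.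

Assumption: the target has no stereocentre and its SMILES carries no axial descriptor, so it is made as drawn; if the hindered 6,8''-axis is configurationally stable, the product is racemic about it.

Ring A is the 2,4-dimethoxyphenyl ring (primed locants; it becomes the 8-linked genistein unit). Ring B is the 2,6-dimethoxyphenyl ring (unprimed locants; it becomes the 6-linked unit).

## Route

Step 1
Reactants: 1 2-bromo-1,3-dimethoxybenzene; 2 (2,4-dimethoxyphenyl)boronic acid
Product: 3 2,2',4',6-tetramethoxy-1,1'-biphenyl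
Conditions: Pd(OAc)2 (2 mol%), 2-dicyclohexylphosphino-2',6'-dimethoxybiphenyl (SPhos, 4 mol%), K3PO4 (3 equiv), toluene/H2O 10:1, 100 °C
Reagents that add atoms: none
Why: Suzuki–Miyaura coupling; SPhos-ligated zerovalent palladium inserts into the hindered, electron-rich C–Br bond, and boron sits on the mono-ortho-substituted partner, which resists protodeboronation.

Step 2
Reactants: 3 2,2',4',6-tetramethoxy-1,1'-biphenyl; 4 (4-methoxyphenyl)acetic acid (2.4 equiv)
Product: 6 3,5'-bis[(4-methoxyphenyl)acetyl]-2,2',4',6-tetramethoxy-1,1'-biphenyl, via mixed anhydride 5 (not isolated)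
Conditions: (CF3CO)2O (6 equiv), 85% H3PO4 (0.3 equiv), CH2Cl2, 0 to 25 °C
Reagents that add atoms: none
Why: Friedel–Crafts acylation through the mixed trifluoroacetic anhydride; each ring reacts once at its most activated free position (para to one OMe, ortho to the other: C5' of ring A, C3 of ring B), the first acyl group deactivates its own ring, and the Brønsted-acid medium leaves the methyl ethers intact.

Step 3
Reactants: 6 3,5'-bis[(4-methoxyphenyl)acetyl]-2,2',4',6-tetramethoxy-1,1'-biphenyl
Product: 7 3,5'-bis[3-hydroxy-2-(4-methoxyphenyl)prop-2-enoyl]-2,2',4',6-tetramethoxy-1,1'-biphenyl (enol form, alkene geometry not fixed)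
Conditions: HCO2Et (10 equiv), NaH (5 equiv), THF, 0 to 25 °C; then 1 M HCl
Reagents that add atoms: ethyl formate (CCOC=O)
Why: Crossed Claisen condensation; the benzylic CH2 of each deoxybenzoin is the only enolisable site, and formylation is driven by formation of the chelated sodium enolate of the β-keto aldehyde.

Step 4
Reactants: 7 3,5'-bis[3-hydroxy-2-(4-methoxyphenyl)prop-2-enoyl]-2,2',4',6-tetramethoxy-1,1'-biphenyl
Product: 11 5,7-dimethoxy-3-(4-methoxyphenyl)-6-[5,7-dimethoxy-3-(4-methoxyphenyl)-4-oxo-4H-chromen-8-yl]-4H-chromen-4-one (hexa-O-methyl ether of the target), via bis(enol trifluoroacetate) 8 (not isolated), via tetrakis(trifluoroacetate) 9 (not isolated), via bis(2-hydroxyaryl) enol 10 (not isolated)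
Conditions: Pd(OCOCF3)2 (20 mol%), K2S2O8 (5 equiv), CF3CO2H/(CF3CO)2O 9:1, 50 °C; evaporate; then MeOH, 25 °C; then HCl (cat.), MeOH, 50 °C
Reagents that add atoms: trifluoroacetic acid (OC(=O)C(F)(F)F)
Why: Proposed new method: in CF3CO2H/(CF3CO)2O the hydroxymethylene groups are masked as enol trifluoroacetates (8), which shields the α-carbon from the oxidant and leaves each aryl ketone carbonyl free to direct cyclopalladation by divalent palladium (five-membered palladacycle, concerted metalation–deprotonation) at the only ortho C–H of its ring (C6' of ring A, C4 of ring B; the other ortho position carries OMe); persulfate oxidises the palladacycle to a tetravalent aryl palladium trifluoroacetate that reductively eliminates the aryl C–O bond (9); methanolysis frees the phenols (10), which cyclodehydrate onto the hydroxymethylene carbon and close both pyranone rings with the 6,8''-connectivity set by where the C–H bonds were; the closest known reaction type is the ketone-directed palladium-catalysed ortho-C–H hydroxylation of aryl ketones with K2S2O8 in CF3CO2H/(CF3CO)2O, joined here to the classical cyclodehydration of 2-hydroxyaryl hydroxymethylene ketones to isoflavones; what is unproven is oxygenation of a C–H flanked by the biaryl axis and the use of an α-(acyloxymethylene) ketone as substrate.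

Step 5
Reactants: 11 hexa-O-methyl ether
Product: 12 5,7-dihydroxy-3-(4-hydroxyphenyl)-6-[5,7-dihydroxy-3-(4-hydroxyphenyl)-4-oxo-4H-chromen-8-yl]-4H-chromen-4-one (target)
Conditions: BBr3 (15 equiv), CH2Cl2, −78 to 25 °C; then H2O
Reagents that add atoms: none
Why: Lewis-acid ether cleavage (BBr3 demethylation) of all six aryl methyl ethers at or below room temperature, where the isoflavone rings do not open and the biaryl linkage cannot isomerise.

## Compound list

1 | 2-bromo-1,3-dimethoxybenzene | COc1cccc(OC)c1Br | starting material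
2 | (2,4-dimethoxyphenyl)boronic acid | COc1ccc(B(O)O)c(OC)c1 | starting material
3 | 2,2',4',6-tetramethoxy-1,1'-biphenyl | COc1ccc(-c2c(OC)cccc2OC)c(OC)c1 | intermediate
4 | (4-methoxyphenyl)acetic acid | COc1ccc(CC(=O)O)cc1 | starting material
5 | (4-methoxyphenyl)acetic trifluoroacetic anhydride (formed in the flask) | COc1ccc(CC(=O)OC(=O)C(F)(F)F)cc1 | intermediate
6 | 3,5'-bis[(4-methoxyphenyl)acetyl]-2,2',4',6-tetramethoxy-1,1'-biphenyl | COc1cc(OC)c(C(=O)Cc2ccc(OC)cc2)cc1-c1c(OC)ccc(C(=O)Cc2ccc(OC)cc2)c1OC | intermediate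
7 | 3,5'-bis[3-hydroxy-2-(4-methoxyphenyl)prop-2-enoyl]-2,2',4',6-tetramethoxy-1,1'-biphenyl | COc1cc(OC)c(C(=O)C(=CO)c2ccc(OC)cc2)cc1-c1c(OC)ccc(C(=O)C(=CO)c2ccc(OC)cc2)c1OC | intermediate
8 | bis(enol trifluoroacetate) of 7 (formed in the flask) | COc1cc(OC)c(C(=O)C(=COC(=O)C(F)(F)F)c2ccc(OC)cc2)cc1-c1c(OC)ccc(C(=O)C(=COC(=O)C(F)(F)F)c2ccc(OC)cc2)c1OC | intermediate
9 | 4,6'-bis(trifluoroacetoxy) derivative of 8 (formed in the flask) | COc1cc(OC)c(C(=O)C(=COC(=O)C(F)(F)F)c2ccc(OC)cc2)c(OC(=O)C(F)(F)F)c1-c1c(OC)cc(OC(=O)C(F)(F)F)c(C(=O)C(=COC(=O)C(F)(F)F)c2ccc(OC)cc2)c1OC | intermediate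
10 | 4,6'-dihydroxy-3,5'-bis[3-hydroxy-2-(4-methoxyphenyl)prop-2-enoyl]-2,2',4',6-tetramethoxy-1,1'-biphenyl (formed in the flask) | COc1cc(OC)c(C(=O)C(=CO)c2ccc(OC)cc2)c(O)c1-c1c(OC)cc(O)c(C(=O)C(=CO)c2ccc(OC)cc2)c1OC | intermediate
11 | 5,7-dimethoxy-3-(4-methoxyphenyl)-6-[5,7-dimethoxy-3-(4-methoxyphenyl)-4-oxo-4H-chromen-8-yl]-4H-chromen-4-one | COc1cc(OC)c2c(=O)c(-c3ccc(OC)cc3)coc2c1-c1c(OC)cc2occ(-c3ccc(OC)cc3)c(=O)c2c1OC | intermediate
12 | 5,7-dihydroxy-3-(4-hydroxyphenyl)-6-[5,7-dihydroxy-3-(4-hydroxyphenyl)-4-oxo-4H-chromen-8-yl]-4H-chromen-4-one | Oc1cc(O)c2c(=O)c(-c3ccc(O)cc3)coc2c1-c1c(O)cc2occ(-c3ccc(O)cc3)c(=O)c2c1O | target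

## Step count and risks

Total steps: 5. Longest linear sequence: 5 steps (1 or 2 → 3 → 6 → 7 → 11 → 12).

**Step 4 (the proposed new step) is the most likely to fail.**
- The C6'–H of ring A lies between the ketone and the biaryl axis and may resist palladation, which would leave a mono-annulated product.
- The anisyl ring could be palladated instead through a six-membered palladacycle.
- Persulfate may attack the electron-rich rings.

The fallback uses known chemistry and moves the oxygenation to the simple ketone stage, closing the rings afterwards through the O1–C2 bond. It sets out from 6 and comes back at 11. Compound 6 is treated with [RuCl2(p-cymene)]2 (5 mol%) and PhI(OCOCF3)2 in CF3CO2H/(CF3CO)2O at 80 °C, the established ketone-directed ortho-C–H oxygenation of aryl ketones. This gives 4,6'-bis(trifluoroacetoxy)-3,5'-bis[(4-methoxyphenyl)acetyl]-2,2',4',6-tetramethoxy-1,1'-biphenyl F1. Aqueous NaHCO3 work-up hydrolyses it to 4,6'-dihydroxy-3,5'-bis[(4-methoxyphenyl)acetyl]-2,2',4',6-tetramethoxy-1,1'-biphenyl F2. Heating F2 with N,N-dimethylformamide dimethyl acetal in toluene at 90 °C forms the bis(dimethylaminomethylene) ketone F3, which closes in the flask by attack of each phenol on the enaminone carbon with loss of dimethylamine, giving 11. This fallback still needs oxygenation at the hindered C6'–H, so it addresses the substrate and oxidant risks but not the steric one.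

**Step 2 is the second risk.** The arylacetyl electrophile can lose CO to give a 4-methoxybenzyl cation, and the second acylation may stall. The fallback builds the deoxybenzoins from the other side; it sets out from 3 and comes back at 6. Double Friedel–Crafts acetylation of 3 (acetyl chloride, AlCl3, CH2Cl2, 0 °C) gives 3,5'-diacetyl-2,2',4',6-tetramethoxy-1,1'-biphenyl F4. A double palladium-catalysed ketone α-arylation with 4-bromoanisole (Pd2(dba)3, Xantphos, NaOtBu, toluene, 80 °C) then gives 6; the product enolate prevents a second arylation at the same carbon.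

**Step 5 is the third risk.** Six-fold cleavage may stop short, and prolonged exposure to strong acid could open and re-close a 5-hydroxy-pyranone ring, which would scramble the 6,8''-linkage. The fallback splits the deprotection into two mechanistically different stages; it sets out from 11 and comes back at 12. BCl3 (CH2Cl2, 0 °C) removes only the two chelated methyl ethers peri to the carbonyls and gives 5-hydroxy-6-[5-hydroxy-7-methoxy-3-(4-methoxyphenyl)-4-oxo-4H-chromen-8-yl]-7-methoxy-3-(4-methoxyphenyl)-4H-chromen-4-one F5. The four remaining ethers are then cleaved by the hard-acid/soft-nucleophile pair AlCl3/EtSH (CH2Cl2, 0 to 25 °C) to give 12.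

## Further compounds

F1 | step 4 | 4,6'-bis(trifluoroacetoxy)-3,5'-bis[(4-methoxyphenyl)acetyl]-2,2',4',6-tetramethoxy-1,1'-biphenyl | COc1cc(OC)c(C(=O)Cc2ccc(OC)cc2)c(OC(=O)C(F)(F)F)c1-c1c(OC)cc(OC(=O)C(F)(F)F)c(C(=O)Cc2ccc(OC)cc2)c1OC
F2 | step 4 | 4,6'-dihydroxy-3,5'-bis[(4-methoxyphenyl)acetyl]-2,2',4',6-tetramethoxy-1,1'-biphenyl | COc1cc(OC)c(C(=O)Cc2ccc(OC)cc2)c(O)c1-c1c(OC)cc(O)c(C(=O)Cc2ccc(OC)cc2)c1OC
F3 | step 4 | 4,6'-dihydroxy-3,5'-bis[3-(dimethylamino)-2-(4-methoxyphenyl)prop-2-enoyl]-2,2',4',6-tetramethoxy-1,1'-biphenyl | COc1cc(OC)c(C(=O)C(=CN(C)C)c2ccc(OC)cc2)c(O)c1-c1c(OC)cc(O)c(C(=O)C(=CN(C)C)c2ccc(OC)cc2)c1OC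
F4 | step 2 | 3,5'-diacetyl-2,2',4',6-tetramethoxy-1,1'-biphenyl | COc1cc(OC)c(C(C)=O)cc1-c1c(OC)ccc(C(C)=O)c1OC
F5 | step 5 | 5-hydroxy-6-[5-hydroxy-7-methoxy-3-(4-methoxyphenyl)-4-oxo-4H-chromen-8-yl]-7-methoxy-3-(4-methoxyphenyl)-4H-chromen-4-one | COc1cc(O)c2c(=O)c(-c3ccc(OC)cc3)coc2c1-c1c(OC)cc2occ(-c3ccc(OC)cc3)c(=O)c2c1O
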